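**Retrosynthetic overview**
1. The strategy rests on C6 and C7, the two atoms shared by the cyclohexane (C5–C6–C7–C8–C9–C10) and the trans-fused α-methylene γ-lactone (O–C6–C7–C11–C12): the single bond C6–C7 completes the carbocycle and leaves the C6 alkoxide next to the C12 ester.
2. Target ⇐ C15 acid from the C15 allylic alcohol (MnO2, then NaClO2) ⇐ 8β-tiglate ⇐ 8β-alcohol, obtained by oxidation and equatorial hydride reduction of the 8α-alcohol delivered by the ring closure.
3. Bicyclic lactone ⇐ open-chain C6 aldehyde carrying an (E)-2-(bromomethyl)enoate (C8 cis to the ester): CrCl2 forms C6–C7 and closes the cyclohexane first, then the chromium alkoxide closes the lactone in the same flask.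
4. Aldehyde ⇐ C7=C11 by a Still–Gennari-type bromo-olefination and Stille hydroxymethylation of a C7 aldehyde; C5–C10 with both stereocentres by an enantioselective boron-enolate Ireland–Claisen rearrangement.
5. Claisen ester ⇐ (E)-allylic alcohol from (S)-4-methoxybenzyl glycidyl ether (source of C8; acetylide opening, carboalumination) + 3-(silyloxymethyl)but-3-enoic acid from 2-methylenepropane-1,3-diol.

Key step: step 19

**Remarks on the chemistry**
- Numbering and faces: atom numbers are those of the elemane skeleton of the target (ring C5–C10; C14 methyl and C1=C2 vinyl on C10; C3=C4–C15 on C5; C11(=C13)–C12 on C7; lactone oxygen on C6). They are used for the open-chain compounds too. α is the face opposite to the C14 methyl.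
- C8: in the chair that gives the trans-lactone (C4 side chain, O6 and C11 equatorial, C14 methyl axial) the 8β-oxygen of the target is axial and syn to the C14 methyl. The ring closure is therefore planned on the 8α-epimer, where that oxygen is equatorial, and C8 is inverted afterwards (steps 21 and 22).
- Alkene geometry: the bromide is made as the (E)-isomer (C8 cis to the ester, trans to CH2Br), because this geometry maps directly onto the trans-fused product in a closed transition state.
- Assumption (step 8): with the bromodiazaborolidine and Et3N in toluene–hexane the ester is taken to give the O-boron ketene acetal with C4 cis to the allylic oxygen, and the (R,R)-controller is taken to lead to the (5R,10S) acid. If a model ester shows the opposite facial sense, the (S,S)-controller is used instead.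

**Route**

Step 1
Reactants: 1 2-methylenepropane-1,3-diol
Product: 2 2-{[(tert-butyldiphenylsilyl)oxy]methyl}prop-2-en-1-ol
Conditions: NaH (1.0 equiv), THF, 0 °C → rt; TBDPSCl (1.0 equiv)
Reagents that add atoms: tert-butyl(chloro)diphenylsilane, CC(C)(C)[Si](Cl)(c1ccccc1)c1ccccc1
Why: Monosilylation of the symmetric diol through its sparingly soluble monosodium alkoxide (Williamson-type O-silylation) should stop at the monoether.

Step 2
Reactants: 2 monosilylated diol
Product: 3 tert-butyl{[2-(chloromethyl)prop-2-en-1-yl]oxy}diphenylsilane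
Conditions: N-chlorosuccinimide, Me2S, CH2Cl2, −20 → 0 °C
Reagents that add atoms: N-chlorosuccinimide, O=C1CCC(=O)N1Cl
Why: Corey–Kim chlorination turns the primary allylic alcohol into the chloride through its alkoxysulfonium salt under conditions that leave the silyl ether alone, and because the allyl unit is symmetric SN2 and SN2' attack give the same product.

Step 3
Reactants: 3 allylic chloride
Product: 5 3-{[(tert-butyldiphenylsilyl)oxy]methyl}but-3-enoic acid, via allylmagnesium chloride 4 (not isolated)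
Conditions: Mg, THF, 0 °C (slow addition of 3); CO2, −78 → 0 °C; 1 M HCl
Reagents that add atoms: carbon dioxide, O=C=O
Why: Grignard formation from the allylic chloride followed by carboxylation with CO2 (the classical route from methallyl chloride to 3-methylbut-3-enoic acid) should give the β,γ-unsaturated acid, the two allyl termini being equivalent so that transposition is without consequence.

Step 4
Reactants: 6 (S)-2-{[(4-methoxybenzyl)oxy]methyl}oxirane
Product: 7 (S)-1-[(4-methoxybenzyl)oxy]pent-4-yn-2-ol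
Conditions: LiC≡CH·H2NCH2CH2NH2, DMSO, 0 °C → rt
Reagents that add atoms: lithium acetylide (ethylenediamine complex), [Li+].[C-]#C
Why: SN2 opening of the terminal epoxide by acetylide at its unsubstituted carbon leaves the oxygen-bearing stereocentre, the future C8, untouched, so its configuration comes from the chiral pool.

Step 5
Reactants: 7 homopropargylic alcohol
Product: 8 (S)-tert-butyl({1-[(4-methoxybenzyl)oxy]pent-4-yn-2-yl}oxy)dimethylsilane
Conditions: TBSCl, imidazole, DMF, rt
Reagents that add atoms: tert-butyl(chloro)dimethylsilane, CC(C)(C)[Si](C)(C)Cl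
Why: Standard silylation of the secondary alcohol with TBSCl and imidazole.

Step 6
Reactants: 8 silyl-protected alkyne
Product: 11 (S,E)-5-[(tert-butyldimethylsilyl)oxy]-6-[(4-methoxybenzyl)oxy]-3-methylhex-2-en-1-ol, via alkenylalane 9 (not isolated), via lithium alkenylalanate 10 (not isolated)
Conditions: AlMe3, Cp2ZrCl2 (25 mol%), CH2Cl2, 0 °C → rt; then n-BuLi, THF, −30 °C; (CH2O)n, rt
Reagents that add atoms: AlMe3, C[Al](C)C; paraformaldehyde (CH2O)n, C=O
Why: Zirconium-catalysed Negishi carboalumination adds methyl and aluminium syn across the terminal alkyne with methyl on the internal carbon, and the alanate formed with n-BuLi is hydroxymethylated by formaldehyde with retention, which fixes the (E)-trisubstituted alkene.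

Step 7
Reactants: 11 (E)-allylic alcohol; 5 butenoic acid
Product: 12 (S,E)-5-[(tert-butyldimethylsilyl)oxy]-6-[(4-methoxybenzyl)oxy]-3-methylhex-2-en-1-yl 3-{[(tert-butyldiphenylsilyl)oxy]methyl}but-3-enoate
Conditions: EDC·HCl, DMAP (5 mol%), CH2Cl2, 0 °C
Reagents that add atoms: none
Why: Carbodiimide (Steglich) esterification at 0 °C with catalytic DMAP should join acid and allylic alcohol without moving the β,γ-double bond into conjugation.

Step 8
Reactants: 12 allylic ester
Product: 15 (2R,3S,5S)-5-[(tert-butyldimethylsilyl)oxy]-2-{3-[(tert-butyldiphenylsilyl)oxy]prop-1-en-2-yl}-6-[(4-methoxybenzyl)oxy]-3-methyl-3-vinylhexanoic acid, via boron ketene acetal 13 (not isolated), via acyloxyborane 14 (not isolated)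
Conditions: (4R,5R)-2-bromo-4,5-diphenyl-1,3-bis{[3,5-bis(trifluoromethyl)phenyl]sulfonyl}-1,3,2-diazaborolidine (1.2 equiv), Et3N, toluene–hexane, −78 °C; then −20 → 4 °C; aqueous work-up
Reagents that add atoms: none
Why: Enantioselective boron-enolate Ireland–Claisen rearrangement: soft enolisation gives the O-boron ketene acetal with C4 cis to the allylic oxygen, which rearranges through a chair with the (E)-alkene so that the relative configuration of C5 and C10 follows from the two double-bond geometries, while the C2-symmetric diazaborolidine on boron selects the face and with it the absolute configuration.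

Step 9
Reactants: 15 Claisen acid
Product: 16 (2R,3S,5S)-5-[(tert-butyldimethylsilyl)oxy]-2-{3-[(tert-butyldiphenylsilyl)oxy]prop-1-en-2-yl}-6-[(4-methoxybenzyl)oxy]-3-methyl-3-vinylhexan-1-ol
Conditions: LiAlH4, Et2O, 0 °C → rt
Reagents that add atoms: none
Why: LiAlH4 reduces the hindered carboxylic acid to the primary alcohol without touching the ethers or alkenes.

Step 10
Reactants: 16 C6 alcohol
Product: 17 triethylsilyl ether of 16 (Et3SiO on C6; configuration unchanged)
Conditions: TESCl, imidazole, CH2Cl2, 0 °C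
Reagents that add atoms: chlorotriethylsilane, CC[Si](Cl)(CC)CC
Why: Silylation of the primary alcohol as its triethylsilyl ether, chosen because it can later be cleaved by mild acid in the presence of the allylic bromide and the other two silyl ethers.

Step 11
Reactants: 17 fully protected tetraol
Product: 18 (2S,4S,5R)-2-[(tert-butyldimethylsilyl)oxy]-5-{3-[(tert-butyldiphenylsilyl)oxy]prop-1-en-2-yl}-4-methyl-6-[(triethylsilyl)oxy]-4-vinylhexan-1-ol
Conditions: DDQ, CH2Cl2–pH 7 buffer (10:1), 0 °C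
Reagents that add atoms: none
Why: Oxidative cleavage of the 4-methoxybenzyl ether by DDQ (hydride abstraction to the oxocarbenium ion, then hydrolysis) frees O7 and leaves the three silyl ethers in place.

Step 12
Reactants: 18 C7 alcohol
Product: 19 (2S,4S,5R)-2-[(tert-butyldimethylsilyl)oxy]-5-{3-[(tert-butyldiphenylsilyl)oxy]prop-1-en-2-yl}-4-methyl-6-[(triethylsilyl)oxy]-4-vinylhexanal
Conditions: Dess–Martin periodinane, NaHCO3, CH2Cl2, 0 °C → rt
Reagents that add atoms: none
Why: Buffered Dess–Martin oxidation should give the α-silyloxy aldehyde without epimerising C8.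

Step 13
Reactants: 20 methyl 2-[bis(2,2,2-trifluoroethoxy)phosphoryl]acetate
Product: 22 methyl 2-[bis(2,2,2-trifluoroethoxy)phosphoryl]-2-bromoacetate, via dibromophosphonoacetate 21 (not isolated)
Conditions: Br2, aq. NaOH (NaOBr), 0 °C; crude dibromide then SnCl2·2H2O, EtOH–H2O, 0 °C
Reagents that add atoms: bromine, BrBr
Why: Exhaustive α-bromination of the phosphonoacetate by hypobromite followed by selective reduction of one C–Br bond with SnCl2 should give the monobromo Horner–Wadsworth–Emmons reagent.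

Step 14
Reactants: 19 C7 aldehyde; 22 bromophosphonoacetate
Product: 23 methyl (2E,4S,6S,7R)-2-bromo-4-[(tert-butyldimethylsilyl)oxy]-7-{3-[(tert-butyldiphenylsilyl)oxy]prop-1-en-2-yl}-6-methyl-8-[(triethylsilyl)oxy]-6-vinyloct-2-enoate
Conditions: t-BuOK, 18-crown-6, THF, −78 °C
Reagents that add atoms: none
Why: Horner–Wadsworth–Emmons olefination with a bis(trifluoroethyl) phosphonate under dissociating conditions (Still–Gennari type) is kinetically controlled and puts C8 cis to the ester, that is, it gives the (E)-α-bromoacrylate.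

Step 15
Reactants: 23 (E)-α-bromoacrylate
Product: 24 methyl (2Z,4S,6S,7R)-4-[(tert-butyldimethylsilyl)oxy]-7-{3-[(tert-butyldiphenylsilyl)oxy]prop-1-en-2-yl}-2-(hydroxymethyl)-6-methyl-8-[(triethylsilyl)oxy]-6-vinyloct-2-enoate
Conditions: Bu3SnCH2OH (1.5 equiv), Pd(PPh3)4 (10 mol%), 1,4-dioxane, 90 °C
Reagents that add atoms: Bu3SnCH2OH, CCCC[Sn](CCCC)(CCCC)CO
Why: Stille coupling of the activated α-bromoacrylate with Bu3SnCH2OH should replace bromine by CH2OH with retention of the alkene geometry.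

Step 16
Reactants: 24 allylic alcohol
Product: 25 methyl (2E,4S,6S,7R)-2-(bromomethyl)-4-[(tert-butyldimethylsilyl)oxy]-7-{3-[(tert-butyldiphenylsilyl)oxy]prop-1-en-2-yl}-6-methyl-8-[(triethylsilyl)oxy]-6-vinyloct-2-enoate
Conditions: CBr4, PPh3, CH2Cl2, 0 °C
Reagents that add atoms: carbon tetrabromide, BrC(Br)(Br)Br
Why: Appel bromination of the primary allylic alcohol is an SN2 displacement at C13 under neutral conditions, so the alkene geometry set in step 14 is kept.

Step 17
Reactants: 25 allylic bromide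
Product: 26 methyl (2E,4S,6S,7R)-2-(bromomethyl)-4-[(tert-butyldimethylsilyl)oxy]-7-{3-[(tert-butyldiphenylsilyl)oxy]prop-1-en-2-yl}-8-hydroxy-6-methyl-6-vinyloct-2-enoate
Conditions: PPTS (cat.), MeOH–CH2Cl2, 0 °C
Reagents that add atoms: none
Why: Acid-catalysed methanolysis removes the primary triethylsilyl ether much faster than the secondary TBS and the primary TBDPS ethers.

Step 18
Reactants: 26 bromo alcohol
Product: 27 methyl (2E,4S,6S,7R)-2-(bromomethyl)-4-[(tert-butyldimethylsilyl)oxy]-7-{3-[(tert-butyldiphenylsilyl)oxy]prop-1-en-2-yl}-6-methyl-8-oxo-6-vinyloct-2-enoate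
Conditions: Dess–Martin periodinane, NaHCO3, CH2Cl2, 0 °C; used at once
Reagents that add atoms: none
Why: Buffered Dess–Martin oxidation gives the β,γ-unsaturated aldehyde, which is taken on at once so that C5 does not epimerise and the C3=C4 bond does not move into conjugation.

Step 19
Reactants: 27 (E)-2-(bromomethyl)enoate aldehyde
Product: 30 (5R,6R,7S,8S,10S)-8-[(tert-butyldimethylsilyl)oxy]-15-[(tert-butyldiphenylsilyl)oxy]elema-1,3,11(13)-trien-12,6-olide, via allylchromium dichloride 28 (not isolated), via chromium alkoxide 29 (not isolated)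
Conditions: CrCl2 (5 equiv), THF (0.005 M, slow addition of 27), rt; aq. NH4Cl
Reagents that add atoms: none
Why: Two equivalents of divalent chromium reduce the allylic C–Br bond of 27 to the trivalent allylchromium 28, which adds through C7 to the C6 aldehyde with allylic transposition in a closed six-membered chair; the closest known reaction is the intramolecular Nozaki–Hiyama–Kishi-type allylation of aldehydes by 2-(bromomethyl)acrylates. The carbocycle closes 6-exo-trig at the aldehyde carbon, and the chromium alkoxide 29 then closes the lactone by 5-exo-trig acyl substitution at the methyl ester with loss of methoxide, which also leaves C11=C13 as the exocyclic methylene. C6 and C7 are set together in a trans-decalin-like double chair: the (E)-alkene has C8 trans to CH2Cr, so C5 and C8 are both equatorial on the chromium-containing chair and O6 and C11 come out trans-diequatorial on the carbocycle. Which face of each partner reacts is decided by the resident C5, C8 and C10 centres, because only one carbocyclic chair has the C4 side chain and the 8α-silyloxy group equatorial with just the C14 methyl axial, whereas the flipped chair would carry the vinyl group, the C4 side chain and the silyloxy group axial. The step therefore needs the 6α-O/7β-C11 trans pair relative to C5, and the all-equatorial chair together with the fixed alkene geometry secures it; with the 8β-epimer the same chair would force the silyloxy group axial and syn to C14, which is why C8 is corrected only after this step.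

Step 20
Reactants: 30 bicyclic lactone
Product: 31 (5R,6R,7R,8S,10S)-15-[(tert-butyldiphenylsilyl)oxy]-8-hydroxyelema-1,3,11(13)-trien-12,6-olide
Conditions: p-TsOH·H2O (0.2 equiv), MeOH–CH2Cl2, 0 °C → rt
Reagents that add atoms: none
Why: Acid-catalysed methanolysis cleaves the secondary TBS ether, whereas the much more acid-stable primary TBDPS ether should survive.

Step 21
Reactants: 31 8α-alcohol
Product: 32 (5R,6R,7S,10S)-15-[(tert-butyldiphenylsilyl)oxy]-8-oxoelema-1,3,11(13)-trien-12,6-olide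
Conditions: Dess–Martin periodinane, NaHCO3, CH2Cl2, 0 °C; used at once
Reagents that add atoms: none
Why: Buffered Dess–Martin oxidation converts the equatorial 8α-alcohol into the C8 ketone under non-basic conditions, which should avoid enolisation towards C7 and β-elimination of the lactone carboxylate.

Step 22
Reactants: 32 C8 ketone
Product: 33 (5R,6R,7R,8R,10S)-15-[(tert-butyldiphenylsilyl)oxy]-8-hydroxyelema-1,3,11(13)-trien-12,6-olide
Conditions: LiAlH(OtBu)3, THF, −78 → −30 °C
Reagents that add atoms: none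
Why: Hydride reduction of the cyclohexanone with the bulky LiAlH(OtBu)3: axial attack at C8 from the β-face is blocked by the syn-axial C14 methyl, so hydride should enter along the equatorial trajectory from the α-face and give the axial 8β-alcohol.

Step 23
Reactants: 33 8β-alcohol; 34 tiglic acid
Product: 36 (5R,6R,7R,8R,10S)-15-[(tert-butyldiphenylsilyl)oxy]-8-{[(E)-2-methylbut-2-enoyl]oxy}elema-1,3,11(13)-trien-12,6-olide, via mixed anhydride 35 (not isolated)
Conditions: 34, 2,4,6-trichlorobenzoyl chloride, Et3N, THF, rt; then 33, DMAP, toluene, rt → 40 °C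
Reagents that add atoms: none
Why: Yamaguchi esterification: the mixed anhydride of tiglic acid acylates the hindered axial alcohol under DMAP catalysis, and the (E)-geometry of the acid is kept.

Step 24
Reactants: 36 silyl-protected tiglate
Product: 37 (5R,6R,7R,8R,10S)-15-hydroxy-8-{[(E)-2-methylbut-2-enoyl]oxy}elema-1,3,11(13)-trien-12,6-olide
Conditions: HF·pyridine, pyridine, THF, 0 °C → rt
Reagents that add atoms: none
Why: Desilylation of the primary allylic TBDPS ether by fluoride under the mildly acidic conditions of buffered HF·pyridine should leave the tiglate and the lactone intact.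

Step 25
Reactants: 37 C15 allylic alcohol
Product: 38 (5R,6R,7R,8R,10S)-8-{[(E)-2-methylbut-2-enoyl]oxy}-15-oxoelema-1,3,11(13)-trien-12,6-olide
Conditions: MnO2 (activated, excess), CH2Cl2, rt
Reagents that add atoms: none
Why: MnO2 oxidises the allylic alcohol selectively to the 2-substituted acrolein.

Step 26
Reactants: 38 C15 enal
Product: 39 (5R,6R,7R,8R,10S)-8-{[(E)-2-methylbut-2-enoyl]oxy}elema-1,3,11(13)-trien-12,6-olid-15-oic acid (CNP0256928.1)
Conditions: NaClO2, NaH2PO4, 2-methyl-2-butene, t-BuOH–H2O, 0 °C → rt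
Reagents that add atoms: NaClO2, [Na+].[O-]Cl=O
Why: Pinnick oxidation converts the enal into the acrylic acid, with 2-methyl-2-butene trapping hypochlorous acid so that the other alkenes are not chlorinated.

**Compound list**

1 | 2-methylenepropane-1,3-diol | C=C(CO)CO | starting material
2 | 2-{[(tert-butyldiphenylsilyl)oxy]methyl}prop-2-en-1-ol | C=C(CO)CO[Si](c1ccccc1)(c1ccccc1)C(C)(C)C | intermediate
3 | tert-butyl{[2-(chloromethyl)prop-2-en-1-yl]oxy}diphenylsilane | C=C(CCl)CO[Si](c1ccccc1)(c1ccccc1)C(C)(C)C | intermediate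
4 | (2-{[(tert-butyldiphenylsilyl)oxy]methyl}prop-2-en-1-yl)magnesium chloride | C=C(C[Mg]Cl)CO[Si](c1ccccc1)(c1ccccc1)C(C)(C)C | intermediate
5 | 3-{[(tert-butyldiphenylsilyl)oxy]methyl}but-3-enoic acid | C=C(CO[Si](c1ccccc1)(c1ccccc1)C(C)(C)C)CC(=O)O | intermediate
6 | (S)-2-{[(4-methoxybenzyl)oxy]methyl}oxirane ((S)-4-methoxybenzyl glycidyl ether) | COc1ccc(COC[C@@H]2CO2)cc1 | starting material
7 | (S)-1-[(4-methoxybenzyl)oxy]pent-4-yn-2-ol | COc1ccc(COC[C@@H](O)CC#C)cc1 | intermediate
8 | (S)-tert-butyl({1-[(4-methoxybenzyl)oxy]pent-4-yn-2-yl}oxy)dimethylsilane | COc1ccc(COC[C@@H](O[Si](C)(C)C(C)(C)C)CC#C)cc1 | intermediate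
9 | dimethyl{(1E,4S)-4-[(tert-butyldimethylsilyl)oxy]-5-[(4-methoxybenzyl)oxy]-2-methylpent-1-en-1-yl}alane | C[Al](C)/C=C(\C)C[C@H](O[Si](C)(C)C(C)(C)C)COCc1ccc(OC)cc1 | intermediate
10 | lithium butyl{(1E,4S)-4-[(tert-butyldimethylsilyl)oxy]-5-[(4-methoxybenzyl)oxy]-2-methylpent-1-en-1-yl}dimethylaluminate | [Li+].CCCC[Al-](C)(C)/C=C(\C)C[C@H](O[Si](C)(C)C(C)(C)C)COCc1ccc(OC)cc1 | intermediate
11 | (S,E)-5-[(tert-butyldimethylsilyl)oxy]-6-[(4-methoxybenzyl)oxy]-3-methylhex-2-en-1-ol | OC/C=C(\C)C[C@H](O[Si](C)(C)C(C)(C)C)COCc1ccc(OC)cc1 | intermediate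
12 | (S,E)-5-[(tert-butyldimethylsilyl)oxy]-6-[(4-methoxybenzyl)oxy]-3-methylhex-2-en-1-yl 3-{[(tert-butyldiphenylsilyl)oxy]methyl}but-3-enoate | C=C(CO[Si](c1ccccc1)(c1ccccc1)C(C)(C)C)CC(=O)OC/C=C(\C)C[C@H](O[Si](C)(C)C(C)(C)C)COCc1ccc(OC)cc1 | intermediate
13 | O-boron ketene acetal of ester 12 (C4 cis to the allylic oxygen; boron in the (4R,5R)-4,5-diphenyl-1,3-bis{[3,5-bis(trifluoromethyl)phenyl]sulfonyl}-1,3,2-diazaborolidin-2-yl group) | C=C(CO[Si](c1ccccc1)(c1ccccc1)C(C)(C)C)/C=C(/OB1N(S(=O)(=O)c2cc(cc(c2)C(F)(F)F)C(F)(F)F)[C@H](c2ccccc2)[C@@H](c2ccccc2)N1S(=O)(=O)c1cc(cc(c1)C(F)(F)F)C(F)(F)F)OC/C=C(\C)C[C@H](O[Si](C)(C)C(C)(C)C)COCc1ccc(OC)cc1 | intermediate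
14 | acyloxyborane of acid 15 (carboxyl oxygen bound to the same diazaborolidin-2-yl boron) | O=C(OB1N(S(=O)(=O)c2cc(cc(c2)C(F)(F)F)C(F)(F)F)[C@H](c2ccccc2)[C@@H](c2ccccc2)N1S(=O)(=O)c1cc(cc(c1)C(F)(F)F)C(F)(F)F)[C@@H](C(=C)CO[Si](c1ccccc1)(c1ccccc1)C(C)(C)C)[C@](C)(C=C)C[C@H](O[Si](C)(C)C(C)(C)C)COCc1ccc(OC)cc1 | intermediate
15 | (2R,3S,5S)-5-[(tert-butyldimethylsilyl)oxy]-2-{3-[(tert-butyldiphenylsilyl)oxy]prop-1-en-2-yl}-6-[(4-methoxybenzyl)oxy]-3-methyl-3-vinylhexanoic acid | OC(=O)[C@@H](C(=C)CO[Si](c1ccccc1)(c1ccccc1)C(C)(C)C)[C@](C)(C=C)C[C@H](O[Si](C)(C)C(C)(C)C)COCc1ccc(OC)cc1 | intermediate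
16 | (2R,3S,5S)-5-[(tert-butyldimethylsilyl)oxy]-2-{3-[(tert-butyldiphenylsilyl)oxy]prop-1-en-2-yl}-6-[(4-methoxybenzyl)oxy]-3-methyl-3-vinylhexan-1-ol | OC[C@@H](C(=C)CO[Si](c1ccccc1)(c1ccccc1)C(C)(C)C)[C@](C)(C=C)C[C@H](O[Si](C)(C)C(C)(C)C)COCc1ccc(OC)cc1 | intermediate
17 | triethylsilyl ether of 16 (Et3SiO on C6, TBSO on C8, 4-methoxybenzyloxy on C7, TBDPSO on C15) | CC[Si](CC)(CC)OC[C@@H](C(=C)CO[Si](c1ccccc1)(c1ccccc1)C(C)(C)C)[C@](C)(C=C)C[C@H](O[Si](C)(C)C(C)(C)C)COCc1ccc(OC)cc1 | intermediate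
18 | (2S,4S,5R)-2-[(tert-butyldimethylsilyl)oxy]-5-{3-[(tert-butyldiphenylsilyl)oxy]prop-1-en-2-yl}-4-methyl-6-[(triethylsilyl)oxy]-4-vinylhexan-1-ol | CC[Si](CC)(CC)OC[C@@H](C(=C)CO[Si](c1ccccc1)(c1ccccc1)C(C)(C)C)[C@](C)(C=C)C[C@H](O[Si](C)(C)C(C)(C)C)CO | intermediate
19 | (2S,4S,5R)-2-[(tert-butyldimethylsilyl)oxy]-5-{3-[(tert-butyldiphenylsilyl)oxy]prop-1-en-2-yl}-4-methyl-6-[(triethylsilyl)oxy]-4-vinylhexanal | CC[Si](CC)(CC)OC[C@@H](C(=C)CO[Si](c1ccccc1)(c1ccccc1)C(C)(C)C)[C@](C)(C=C)C[C@H](O[Si](C)(C)C(C)(C)C)C=O | intermediate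
20 | methyl 2-[bis(2,2,2-trifluoroethoxy)phosphoryl]acetate | COC(=O)CP(=O)(OCC(F)(F)F)OCC(F)(F)F | starting material
21 | methyl 2-[bis(2,2,2-trifluoroethoxy)phosphoryl]-2,2-dibromoacetate | COC(=O)C(Br)(Br)P(=O)(OCC(F)(F)F)OCC(F)(F)F | intermediate
22 | methyl 2-[bis(2,2,2-trifluoroethoxy)phosphoryl]-2-bromoacetate (racemic) | COC(=O)C(Br)P(=O)(OCC(F)(F)F)OCC(F)(F)F | intermediate
23 | methyl (2E,4S,6S,7R)-2-bromo-4-[(tert-butyldimethylsilyl)oxy]-7-{3-[(tert-butyldiphenylsilyl)oxy]prop-1-en-2-yl}-6-methyl-8-[(triethylsilyl)oxy]-6-vinyloct-2-enoate | CC[Si](CC)(CC)OC[C@@H](C(=C)CO[Si](c1ccccc1)(c1ccccc1)C(C)(C)C)[C@](C)(C=C)C[C@H](O[Si](C)(C)C(C)(C)C)/C=C(/Br)C(=O)OC | intermediate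
24 | methyl (2Z,4S,6S,7R)-4-[(tert-butyldimethylsilyl)oxy]-7-{3-[(tert-butyldiphenylsilyl)oxy]prop-1-en-2-yl}-2-(hydroxymethyl)-6-methyl-8-[(triethylsilyl)oxy]-6-vinyloct-2-enoate | CC[Si](CC)(CC)OC[C@@H](C(=C)CO[Si](c1ccccc1)(c1ccccc1)C(C)(C)C)[C@](C)(C=C)C[C@H](O[Si](C)(C)C(C)(C)C)/C=C(/CO)C(=O)OC | intermediate
25 | methyl (2E,4S,6S,7R)-2-(bromomethyl)-4-[(tert-butyldimethylsilyl)oxy]-7-{3-[(tert-butyldiphenylsilyl)oxy]prop-1-en-2-yl}-6-methyl-8-[(triethylsilyl)oxy]-6-vinyloct-2-enoate | CC[Si](CC)(CC)OC[C@@H](C(=C)CO[Si](c1ccccc1)(c1ccccc1)C(C)(C)C)[C@](C)(C=C)C[C@H](O[Si](C)(C)C(C)(C)C)/C=C(/CBr)C(=O)OC | intermediate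
26 | methyl (2E,4S,6S,7R)-2-(bromomethyl)-4-[(tert-butyldimethylsilyl)oxy]-7-{3-[(tert-butyldiphenylsilyl)oxy]prop-1-en-2-yl}-8-hydroxy-6-methyl-6-vinyloct-2-enoate | OC[C@@H](C(=C)CO[Si](c1ccccc1)(c1ccccc1)C(C)(C)C)[C@](C)(C=C)C[C@H](O[Si](C)(C)C(C)(C)C)/C=C(/CBr)C(=O)OC | intermediate
27 | methyl (2E,4S,6S,7R)-2-(bromomethyl)-4-[(tert-butyldimethylsilyl)oxy]-7-{3-[(tert-butyldiphenylsilyl)oxy]prop-1-en-2-yl}-6-methyl-8-oxo-6-vinyloct-2-enoate (key-step precursor; C5 R, C8 S, C10 S) | O=C[C@@H](C(=C)CO[Si](c1ccccc1)(c1ccccc1)C(C)(C)C)[C@](C)(C=C)C[C@H](O[Si](C)(C)C(C)(C)C)/C=C(/CBr)C(=O)OC | intermediate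
28 | allylchromium dichloride from 27 (CrCl2 on C13, C8 trans to CH2Cr; solvent ligands omitted) | O=C[C@@H](C(=C)CO[Si](c1ccccc1)(c1ccccc1)C(C)(C)C)[C@](C)(C=C)C[C@H](O[Si](C)(C)C(C)(C)C)/C=C(/C[Cr](Cl)Cl)C(=O)OC | intermediate
29 | ring-closed chromium alkoxide (cyclohexane formed, OCrCl2 on C6, methyl 2-propenoate unit on C7, configuration as in 30) | C=C[C@]1(C)C[C@H](O[Si](C)(C)C(C)(C)C)[C@@H](C(=C)C(=O)OC)[C@H](O[Cr](Cl)Cl)[C@H]1C(=C)CO[Si](c1ccccc1)(c1ccccc1)C(C)(C)C | intermediate
30 | (5R,6R,7S,8S,10S)-8-[(tert-butyldimethylsilyl)oxy]-15-[(tert-butyldiphenylsilyl)oxy]elema-1,3,11(13)-trien-12,6-olide (8α-OTBS, trans-fused lactone; key-step product) | C=C[C@]1(C)C[C@H](O[Si](C)(C)C(C)(C)C)[C@H]2C(=C)C(=O)O[C@@H]2[C@H]1C(=C)CO[Si](c1ccccc1)(c1ccccc1)C(C)(C)C | intermediate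
31 | (5R,6R,7R,8S,10S)-15-[(tert-butyldiphenylsilyl)oxy]-8-hydroxyelema-1,3,11(13)-trien-12,6-olide (8α-OH) | C=C[C@]1(C)C[C@H](O)[C@H]2C(=C)C(=O)O[C@@H]2[C@H]1C(=C)CO[Si](c1ccccc1)(c1ccccc1)C(C)(C)C | intermediate
32 | (5R,6R,7S,10S)-15-[(tert-butyldiphenylsilyl)oxy]-8-oxoelema-1,3,11(13)-trien-12,6-olide | C=C[C@]1(C)CC(=O)[C@H]2C(=C)C(=O)O[C@@H]2[C@H]1C(=C)CO[Si](c1ccccc1)(c1ccccc1)C(C)(C)C | intermediate
33 | (5R,6R,7R,8R,10S)-15-[(tert-butyldiphenylsilyl)oxy]-8-hydroxyelema-1,3,11(13)-trien-12,6-olide (8β-OH) | C=C[C@]1(C)C[C@@H](O)[C@H]2C(=C)C(=O)O[C@@H]2[C@H]1C(=C)CO[Si](c1ccccc1)(c1ccccc1)C(C)(C)C | intermediate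
34 | tiglic acid ((E)-2-methylbut-2-enoic acid) | C/C=C(\C)C(=O)O | starting material
35 | (E)-2-methylbut-2-enoic 2,4,6-trichlorobenzoic anhydride | C/C=C(\C)C(=O)OC(=O)c1c(Cl)cc(Cl)cc1Cl | intermediate
36 | (5R,6R,7R,8R,10S)-15-[(tert-butyldiphenylsilyl)oxy]-8-{[(E)-2-methylbut-2-enoyl]oxy}elema-1,3,11(13)-trien-12,6-olide | C=C[C@]1(C)C[C@@H](OC(=O)/C(C)=C/C)[C@H]2C(=C)C(=O)O[C@@H]2[C@H]1C(=C)CO[Si](c1ccccc1)(c1ccccc1)C(C)(C)C | intermediate
37 | (5R,6R,7R,8R,10S)-15-hydroxy-8-{[(E)-2-methylbut-2-enoyl]oxy}elema-1,3,11(13)-trien-12,6-olide | C=C[C@]1(C)C[C@@H](OC(=O)/C(C)=C/C)[C@H]2C(=C)C(=O)O[C@@H]2[C@H]1C(=C)CO | intermediate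
38 | (5R,6R,7R,8R,10S)-8-{[(E)-2-methylbut-2-enoyl]oxy}-15-oxoelema-1,3,11(13)-trien-12,6-olide | C=C[C@]1(C)C[C@@H](OC(=O)/C(C)=C/C)[C@H]2C(=C)C(=O)O[C@@H]2[C@H]1C(=C)C=O | intermediate
39 | (5R,6R,7R,8R,10S)-8-{[(E)-2-methylbut-2-enoyl]oxy}elema-1,3,11(13)-trien-12,6-olid-15-oic acid (CNP0256928.1) | C=C[C@]1(C)C[C@@H](OC(=O)/C(C)=C/C)[C@H]2C(=C)C(=O)O[C@@H]2[C@H]1C(=C)C(=O)O | target

**Step count**
Total step count: 26 (steps 1–3 make acid 5, step 13 makes reagent 22).
Longest linear sequence: 22 steps (steps 4–12 and 14–26, from compound 6).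

**Three steps most likely to fail**

Step 19 (ring closure). What may go wrong: reductive 1,4-elimination of the C8 silyloxy group from the allylchromium, or closure through a boat-like arrangement that erodes the trans fusion. The fallback replaces the organochromium addition by a radical bond formation that does not depend on the alkene geometry. It sets out from allylic alcohol 24, which is acetylated (Ac2O, pyridine) to the allylic acetate F1. The triethylsilyl group is removed (PPTS, MeOH) to give the alcohol F2, which is oxidised (Dess–Martin periodinane, NaHCO3) to the aldehyde F3. SmI2 (2.2 equiv, THF, t-BuOH, −78 °C) then reduces the aldehyde to a ketyl radical that adds 6-exo-trig to C7 of the acrylate. The samarium enolate expels acetate to give the exocyclic methylene, and the samarium alkoxide lactonises. The same all-equatorial chair applies, and the route is rejoined at lactone 30.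

Step 8 (Ireland–Claisen rearrangement). What may go wrong: low facial control by the boron controller, formation of the dienolate with the other geometry, or cleavage of an ether by the Lewis-acidic bromoborane. The fallback gives up reagent control and relies on the resident C8 centre for a separation. It sets out from ester 12, which is enolised with LDA in THF at −78 °C and trapped with Me3SiCl as the kinetic silyl ketene acetal F4 (C4 cis to the allylic oxygen). On warming F4 rearranges through the same chair to the silyl ester F5 and its C5,C10-diastereomeric silyl ester F6. Both are hydrolysed in the work-up, giving acid 15 and the (2S,3R,5S)-acid F7. Because C8 is already fixed, these two acids are diastereomers and are separated by chromatography. The route is rejoined at acid 15.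

Step 22 (reduction at C8). What may go wrong: insufficient facial selectivity of hydride delivery, or base-induced loss of the lactone carboxylate from the β-acyloxy ketone before reduction. The fallback avoids the ketone and inverts C8 by displacement (Lattrell–Dax inversion). It sets out from the 8α-alcohol 31, which is converted (Tf2O, pyridine, CH2Cl2, −20 °C) into the equatorial triflate F8. Tetrabutylammonium nitrite in toluene at rt displaces the triflate with inversion to the axial nitrite ester F9; the approach past the C14 methyl is expected to be slow. F9 is hydrolysed during aqueous work-up, and the route is rejoined at the 8β-alcohol 33.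

**Further compounds**

F1 | step 19 | methyl (2Z,4S,6S,7R)-2-(acetoxymethyl)-4-[(tert-butyldimethylsilyl)oxy]-7-{3-[(tert-butyldiphenylsilyl)oxy]prop-1-en-2-yl}-6-methyl-8-[(triethylsilyl)oxy]-6-vinyloct-2-enoate | CC[Si](CC)(CC)OC[C@@H](C(=C)CO[Si](c1ccccc1)(c1ccccc1)C(C)(C)C)[C@](C)(C=C)C[C@H](O[Si](C)(C)C(C)(C)C)/C=C(/COC(C)=O)C(=O)OC
F2 | step 19 | methyl (2Z,4S,6S,7R)-2-(acetoxymethyl)-4-[(tert-butyldimethylsilyl)oxy]-7-{3-[(tert-butyldiphenylsilyl)oxy]prop-1-en-2-yl}-8-hydroxy-6-methyl-6-vinyloct-2-enoate | OC[C@@H](C(=C)CO[Si](c1ccccc1)(c1ccccc1)C(C)(C)C)[C@](C)(C=C)C[C@H](O[Si](C)(C)C(C)(C)C)/C=C(/COC(C)=O)C(=O)OC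
F3 | step 19 | methyl (2Z,4S,6S,7R)-2-(acetoxymethyl)-4-[(tert-butyldimethylsilyl)oxy]-7-{3-[(tert-butyldiphenylsilyl)oxy]prop-1-en-2-yl}-6-methyl-8-oxo-6-vinyloct-2-enoate | O=C[C@@H](C(=C)CO[Si](c1ccccc1)(c1ccccc1)C(C)(C)C)[C@](C)(C=C)C[C@H](O[Si](C)(C)C(C)(C)C)/C=C(/COC(C)=O)C(=O)OC
F4 | step 8 | trimethylsilyl ketene acetal of ester 12 (C4 cis to the allylic oxygen) | C=C(CO[Si](c1ccccc1)(c1ccccc1)C(C)(C)C)/C=C(/O[Si](C)(C)C)OC/C=C(\C)C[C@H](O[Si](C)(C)C(C)(C)C)COCc1ccc(OC)cc1
F5 | step 8 | trimethylsilyl ester of acid 15 | C[Si](C)(C)OC(=O)[C@@H](C(=C)CO[Si](c1ccccc1)(c1ccccc1)C(C)(C)C)[C@](C)(C=C)C[C@H](O[Si](C)(C)C(C)(C)C)COCc1ccc(OC)cc1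
F6 | step 8 | trimethylsilyl ester of the (2S,3R,5S)-acid | C[Si](C)(C)OC(=O)[C@H](C(=C)CO[Si](c1ccccc1)(c1ccccc1)C(C)(C)C)[C@@](C)(C=C)C[C@H](O[Si](C)(C)C(C)(C)C)COCc1ccc(OC)cc1
F7 | step 8 | (2S,3R,5S)-5-[(tert-butyldimethylsilyl)oxy]-2-{3-[(tert-butyldiphenylsilyl)oxy]prop-1-en-2-yl}-6-[(4-methoxybenzyl)oxy]-3-methyl-3-vinylhexanoic acid | OC(=O)[C@H](C(=C)CO[Si](c1ccccc1)(c1ccccc1)C(C)(C)C)[C@@](C)(C=C)C[C@H](O[Si](C)(C)C(C)(C)C)COCc1ccc(OC)cc1
F8 | step 22 | 8α-trifluoromethanesulfonate of alcohol 31 | C=C[C@]1(C)C[C@H](OS(=O)(=O)C(F)(F)F)[C@H]2C(=C)C(=O)O[C@@H]2[C@H]1C(=C)CO[Si](c1ccccc1)(c1ccccc1)C(C)(C)C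
F9 | step 22 | 8β-nitrite ester (O-nitroso derivative of alcohol 33) | C=C[C@]1(C)C[C@@H](ON=O)[C@H]2C(=C)C(=O)O[C@@H]2[C@H]1C(=C)CO[Si](c1ccccc1)(c1ccccc1)C(C)(C)C
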